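**Plan**

1. Retrosynthesis, first cut: the bond between the bridging CH2 and the cyclohexadienone ring (Mannich-base / ortho-quinone-methide alkylation). This gives the aromatic Mannich base 16 and the chiral enolised trione 11.
2. Second cut, in 11: two bonds of the six-membered carbocycle, C(CH3)–C(OH) and C(OH)–C(quaternary). This gives the prenylated keto ester 3 and a masked 3-oxopentanoyl unit.
3. Feature used: the dienone ring is an enolised cyclohexane-1,3,5-trione, a folded tetraketide in which ring C–O carbons alternate with alpha carbons. Its quaternary carbon lies between two ring C–O carbons and carries the exocyclic 2-methylpropanoyl C=O, so it is the alpha carbon of a keto ester; the ring C–OH carbon next to C–CH3 is that ester's carbonyl carbon.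
4. Forward: 3 is O-acylated to enol ester 8. In the key step the acyl group moves from O to C and the carbocycle closes by Claisen condensation in the same flask. Enol ether hydrolysis gives 11. The aromatic ring comes from phloroglucinol (acylated, C-prenylated, aminomethylated) and is attached through CH2 last.
5. Stereochemistry: the only stereocentre, the quaternary ring carbon, is set in the key step by a chiral 4-aminopyridine catalyst and carried through unchanged.

Key step: step 5

Assumption: enolised triones are drawn as one tautomer, 8 is taken as the single Z enol ester, and the sense of induction of the catalyst on this substrate class is not established, so the (S)-catalyst is written and its mirror image would be used if it led to the (S)-series.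

**Route**

Step 1
Reactants: 1 methyl 4-methyl-3-oxopentanoate; 2 1-bromo-3-methylbut-2-ene (prenyl bromide)
Product: 3 methyl 4-methyl-2-(3-methylbut-2-en-1-yl)-3-oxopentanoate (racemic, labile alpha centre)
Conditions: K2CO3, acetone, reflux
Reagents that add atoms: none
Why: C-alkylation of the doubly stabilised keto ester enolate (acetoacetic ester alkylation) should give the mono-prenyl compound, whose alpha centre is labile and is destroyed later.

Step 2
Reactants: 4 methyl 3-oxopentanoate
Product: 5 methyl (2E)-3-methoxypent-2-enoate
Conditions: HC(OMe)3, H2SO4 (cat.), MeOH, rt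
Reagents that add atoms: trimethyl orthoformate, COC(OC)OC
Why: Acid-catalysed ketalisation by the orthoester and loss of methanol (enol ether formation) should give the conjugated enol ether, the E isomer with methoxy trans to the ester being the thermodynamic one.

Step 3
Reactants: 5 methyl (2E)-3-methoxypent-2-enoate
Product: 6 (2E)-3-methoxypent-2-enoic acid
Conditions: NaOH, MeOH–H2O, 60 °C; then cold 1 M HCl to pH 3
Reagents that add atoms: sodium hydroxide, [Na+].[OH-]
Why: Saponification of the vinylogous carbonate ester, with brief cold acidification so that the enol ether is not hydrolysed.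

Step 4
Reactants: 6 (2E)-3-methoxypent-2-enoic acid; 3 methyl 4-methyl-2-(3-methylbut-2-en-1-yl)-3-oxopentanoate
Product: 8 methyl (2Z)-3-{[(2E)-3-methoxypent-2-enoyl]oxy}-4-methyl-2-(3-methylbut-2-en-1-yl)pent-2-enoate, via acid chloride 7 (not isolated)
Conditions: (COCl)2, DMF (cat.), CH2Cl2, 0 °C to rt, evaporate; then 3, pyridine, CH2Cl2, 0 °C to rt
Reagents that add atoms: none
Why: Acid chloride formation followed by O-acylation of the enol of 3 in pyridine (enol ester formation) should be favoured because the fully substituted alpha carbon resists C-acylation, and the hydrogen-bonded enol should give the Z enol ester.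

Step 5
Reactants: 8 methyl (2Z)-3-{[(2E)-3-methoxypent-2-enoyl]oxy}-4-methyl-2-(3-methylbut-2-en-1-yl)pent-2-enoate
Product: 10 (6R)-5-hydroxy-3-methoxy-4-methyl-6-(3-methylbut-2-en-1-yl)-6-(2-methylpropanoyl)cyclohexa-2,4-dien-1-one, via C-acylated keto ester 9 (not isolated)
Conditions: (S)-TADMAP [(S)-3-(1-acetoxy-2,2,2-triphenylethyl)-4-(dimethylamino)pyridine] (5 mol %), toluene, 0 °C to rt; then LiN(SiMe3)2 (2.5 equiv), THF, −78 to 20 °C; AcOH quench
Reagents that add atoms: none
Why: Proposed new method: the chiral 4-(dimethylamino)pyridine adds to the enol ester carbonyl of 8 and releases the keto ester enolate as a contact ion pair with the N-acylpyridinium ion, which recombines at carbon to give 9, a Steglich-type 1,3 O-to-C acyl shift whose closest known cases are the chiral-aminopyridine rearrangements of azlactone, benzofuranone and oxindole enol esters and carbonates and the C-acylation of silyl ketene acetals by the same catalyst class (acyclic keto ester enol esters are not documented). LiN(SiMe3)2 then removes a gamma proton of the beta-methoxy enone (its alpha' carbon is quaternary, so no other enolate can cyclise) and the dienolate carbon attacks the methyl ester in an intramolecular Claisen (Dieckmann-type) condensation, mode of closure 6-(enolendo)-exo-trig, driven by loss of methoxide and deprotonation of the acidic product; this copies the acylation pattern of acylphloroglucinol biosynthesis (acyl transfer to an alpha carbon, then ring-closing Claisen condensation). The quaternary stereocentre is created in the first stage and is controlled by the catalyst, whose 1-acetoxy-2,2,2-triphenylethyl arm shields one face of the planar acylpyridinium so that the enolate carbon bonds through one enantiotopic face; the ring closure does not touch it. The step needs C- over O-acylation, secured because the O-acyl isomer re-enters the catalytic cycle while the more stable C-acyl ketone accumulates, and 1,2- over 1,4-attack on the unsaturated acyl unit, secured by the donor methoxy group and the fully substituted beta carbon. It also needs ring closure to outrun reversal of the acyl transfer; only the dienolate isomer with the quaternary carbon cis to the enol ether carbon can close, and proton exchange with HN(SiMe3)2 on warming should equilibrate the isomers.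

Step 6
Reactants: 10 (6R)-5-hydroxy-3-methoxy-4-methyl-6-(3-methylbut-2-en-1-yl)-6-(2-methylpropanoyl)cyclohexa-2,4-dien-1-one
Product: 11 (4R)-3,5-dihydroxy-6-methyl-4-(3-methylbut-2-en-1-yl)-4-(2-methylpropanoyl)cyclohexa-2,5-dien-1-one
Conditions: 1 M aq. HCl, THF, rt
Reagents that add atoms: water, O
Why: Acid-catalysed addition–elimination of water at the enol ether carbon (vinylogous ester hydrolysis) should free the enolised trione without involving the quaternary centre.

Step 7
Reactants: 12 benzene-1,3,5-triol (phloroglucinol); 13 2-methylpropanoyl chloride
Product: 14 2-methyl-1-(2,4,6-trihydroxyphenyl)propan-1-one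
Conditions: AlCl3, nitrobenzene, 0 to 65 °C; aq. HCl work-up
Reagents that add atoms: none
Why: Friedel–Crafts acylation of the electron-rich triol, where the first acyl group deactivates the ring against a second acylation.

Step 8
Reactants: 14 2-methyl-1-(2,4,6-trihydroxyphenyl)propan-1-one; 2 1-bromo-3-methylbut-2-ene
Product: 15 2-methyl-1-[2,4,6-trihydroxy-3-(3-methylbut-2-en-1-yl)phenyl]propan-1-one
Conditions: DBU (1 equiv), THF, 0 °C to rt
Reagents that add atoms: none
Why: C-alkylation of the phenolate at a free ring carbon (C-prenylation of an acylphloroglucinol), with one equivalent of bromide to limit double prenylation.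

Step 9
Reactants: 15 2-methyl-1-[2,4,6-trihydroxy-3-(3-methylbut-2-en-1-yl)phenyl]propan-1-one
Product: 16 1-{3-[(dimethylamino)methyl]-2,4,6-trihydroxy-5-(3-methylbut-2-en-1-yl)phenyl}-2-methylpropan-1-one
Conditions: aq. HNMe2 (40 %), aq. CH2O (37 %), EtOH, 0 °C to rt
Reagents that add atoms: formaldehyde, C=O; dimethylamine, CNC
Why: Mannich reaction at the only free ring position, which lies between two hydroxyl groups.

Step 10
Reactants: 11 (4R)-3,5-dihydroxy-6-methyl-4-(3-methylbut-2-en-1-yl)-4-(2-methylpropanoyl)cyclohexa-2,5-dien-1-one; 16 1-{3-[(dimethylamino)methyl]-2,4,6-trihydroxy-5-(3-methylbut-2-en-1-yl)phenyl}-2-methylpropan-1-one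
Product: 17 (4S)-2-{[2,4,6-trihydroxy-3-(3-methylbut-2-en-1-yl)-5-(2-methylpropanoyl)phenyl]methyl}-3,5-dihydroxy-6-methyl-4-(3-methylbut-2-en-1-yl)-4-(2-methylpropanoyl)cyclohexa-2,5-dien-1-one (CNP0191741.1)
Conditions: 1,4-dioxane, 60 °C, slow N2 stream; then cold dilute citric acid
Reagents that add atoms: none
Why: The acidic trione protonates the benzylic amine, loss of dimethylamine gives an ortho-quinone methide, and the trione enolate adds through its only hydrogen-bearing ring carbon (Mannich-base alkylation of a 1,3-dicarbonyl, Michael addition); the quaternary centre is untouched and its descriptor changes from R to S only because the CIP priorities change.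

**Compound list**

1 | methyl 4-methyl-3-oxopentanoate | COC(=O)CC(=O)C(C)C | starting material
2 | 1-bromo-3-methylbut-2-ene (prenyl bromide) | CC(C)=CCBr | starting material
3 | methyl 4-methyl-2-(3-methylbut-2-en-1-yl)-3-oxopentanoate (racemic) | COC(=O)C(CC=C(C)C)C(=O)C(C)C | intermediate
4 | methyl 3-oxopentanoate | CCC(=O)CC(=O)OC | starting material
5 | methyl (2E)-3-methoxypent-2-enoate | CC/C(OC)=C\C(=O)OC | intermediate
6 | (2E)-3-methoxypent-2-enoic acid | CC/C(OC)=C\C(=O)O | intermediate
7 | (2E)-3-methoxypent-2-enoyl chloride (formed in the flask) | CC/C(OC)=C\C(Cl)=O | intermediate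
8 | methyl (2Z)-3-{[(2E)-3-methoxypent-2-enoyl]oxy}-4-methyl-2-(3-methylbut-2-en-1-yl)pent-2-enoate | CC(C)/C(OC(=O)/C=C(/OC)CC)=C(\CC=C(C)C)C(=O)OC | intermediate
9 | methyl (2R)-2-[(2E)-3-methoxypent-2-enoyl]-4-methyl-2-(3-methylbut-2-en-1-yl)-3-oxopentanoate (formed in the flask) | COC(=O)[C@](CC=C(C)C)(C(=O)C(C)C)C(=O)/C=C(/OC)CC | intermediate
10 | (6R)-5-hydroxy-3-methoxy-4-methyl-6-(3-methylbut-2-en-1-yl)-6-(2-methylpropanoyl)cyclohexa-2,4-dien-1-one | COC1=CC(=O)[C@@](CC=C(C)C)(C(=O)C(C)C)C(O)=C1C | intermediate
11 | (4R)-3,5-dihydroxy-6-methyl-4-(3-methylbut-2-en-1-yl)-4-(2-methylpropanoyl)cyclohexa-2,5-dien-1-one | O=C1C=C(O)[C@@](CC=C(C)C)(C(=O)C(C)C)C(O)=C1C | intermediate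
12 | benzene-1,3,5-triol (phloroglucinol) | Oc1cc(O)cc(O)c1 | starting material
13 | 2-methylpropanoyl chloride | CC(C)C(Cl)=O | starting material
14 | 2-methyl-1-(2,4,6-trihydroxyphenyl)propan-1-one | CC(C)C(=O)c1c(O)cc(O)cc1O | intermediate
15 | 2-methyl-1-[2,4,6-trihydroxy-3-(3-methylbut-2-en-1-yl)phenyl]propan-1-one | CC(C)=CCc1c(O)cc(O)c(C(=O)C(C)C)c1O | intermediate
16 | 1-{3-[(dimethylamino)methyl]-2,4,6-trihydroxy-5-(3-methylbut-2-en-1-yl)phenyl}-2-methylpropan-1-one | CC(C)=CCc1c(O)c(CN(C)C)c(O)c(C(=O)C(C)C)c1O | intermediate
17 | (4S)-2-{[2,4,6-trihydroxy-3-(3-methylbut-2-en-1-yl)-5-(2-methylpropanoyl)phenyl]methyl}-3,5-dihydroxy-6-methyl-4-(3-methylbut-2-en-1-yl)-4-(2-methylpropanoyl)cyclohexa-2,5-dien-1-one | CC(C)=CCc1c(O)c(CC2=C(O)[C@@](CC=C(C)C)(C(=O)C(C)C)C(O)=C(C)C2=O)c(O)c(C(=O)C(C)C)c1O | target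

**Count and risks**

Total steps: 10. Longest linear sequence: 6 steps (steps 2, 3, 4, 5, 6, 10, from methyl 3-oxopentanoate). The route is convergent: three branches meet in steps 4 and 10.

Steps most likely to fail:

1. Step 5 (Proposed new method). What may go wrong:
   - insufficient enantiofacial discrimination in the acylpyridinium–enolate ion pair;
   - loss of enantiopurity by reversible C–C cleavage (ketene/enolate dissociation) before the ring closes;
   - stalling of the ring closure in the unproductive dienolate geometry.

   Fallback: the route sets out from 8 again and gives up catalyst control. Achiral 4-(dimethylamino)pyridine (10 mol %, toluene, rt) performs the Steglich-type acyl shift without induction to give the racemic C-acylated keto ester F1, which is not isolated. LiN(SiMe3)2 in THF closes the ring to the racemic methyl ether F2. F2 is resolved by preparative chromatography on an amylose tris(3,5-dimethylphenylcarbamate) stationary phase. The (R)-enantiomer is compound 10, where the route is rejoined, and the (S)-enantiomer F3 is set aside.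

2. Step 10. What may go wrong:
   - retro-Claisen loss of the 2-methylpropanoyl group from the quaternary carbon, triggered by liberated dimethylamine;
   - self-condensation of the quinone methide;
   - O-alkylation instead of C-alkylation.

   Fallback: the route sets out from 11 and 15, bypassing 16, and uses the classical amine-free formaldehyde condensation. Aqueous formaldehyde (37 %, 1 equiv) is added at 0 °C to 11 and an excess of 15 in NaHCO3-buffered aqueous ethanol. The trione condenses with formaldehyde to a 2-methylene trione, which the free ring carbon of 15 captures. Compound 17, where the route ends, is separated by chromatography from the two symmetrical methylene-bridged products.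

3. Step 6. What may go wrong:
   - acid-promoted cyclisation of the prenyl chain onto the neighbouring enol oxygen;
   - acid-catalysed cleavage of the acyl group from the quaternary carbon.

   Fallback: the route sets out from 10 and cleaves the O–CH3 bond instead of the ring C–O bond. LiCl (5 equiv) in DMF at 70 °C attacks the methyl group in an SN2 reaction with the trione enolate as leaving group. Mild acidification with citric acid gives 11, where the route is rejoined.

Further compounds
F1 | step 5 | methyl 2-[(2E)-3-methoxypent-2-enoyl]-4-methyl-2-(3-methylbut-2-en-1-yl)-3-oxopentanoate (racemic, formed in the flask) | COC(=O)C(CC=C(C)C)(C(=O)C(C)C)C(=O)/C=C(/OC)CC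
F2 | step 5 | 5-hydroxy-3-methoxy-4-methyl-6-(3-methylbut-2-en-1-yl)-6-(2-methylpropanoyl)cyclohexa-2,4-dien-1-one (racemic) | COC1=CC(=O)C(CC=C(C)C)(C(=O)C(C)C)C(O)=C1C
F3 | step 5 | (6S)-5-hydroxy-3-methoxy-4-methyl-6-(3-methylbut-2-en-1-yl)-6-(2-methylpropanoyl)cyclohexa-2,4-dien-1-one | COC1=CC(=O)[C@](CC=C(C)C)(C(=O)C(C)C)C(O)=C1C
F0 | step 10 | none | none
F0 | step 6 | none | none
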